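The route rests on disconnecting the C8–C8a bond of ring A. C8a lies next to the oxygen-bearing C1 of the pyran ring and is the γ-carbon of the cross-conjugated dienone O2–C1=C8a–C4a=C5–C6=O, so reversible addition of a Lewis base at C1 makes C8a nucleophilic. In one operation this vinylogous Morita–Baylis–Hillman aldol closes ring A, forms C8–C8a and sets the C8 carbinol under control of C7. Its precursor is a 4-pyranylidene ketone that carries the epoxy side chain at C3 and, beyond the C6 ketone, a lactic-acid-derived quaternary C7 (methyl, silyloxy) bearing the C8 aldehyde; it is assembled by C-acylation of a 4-methylenepyran.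

Key step: step 19

Remarks on the chemistry:
- Atom numbers C1, O2, C3, C4, C4a, C5–C8, C8a are those of the isochromenone core of 30; C9 is the epoxide carbon on C3. TBS = tert-butyldimethylsilyl, TES = triethylsilyl.
- The exocyclic C4a=C5 bond of 27 and 28 is a push–pull alkene whose two geometries should interconvert; both are drawn with C6 syn to C8a, and either isomer can enter step 19.
- In 29 the TES group may shift from O7 to O8; both isomers give 30 in step 20.
- Commercial (R)-lactic acid is used directly. Steps 12–16 are run beforehand so that the sensitive methylenepyran 18 is acylated as soon as it is made.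

Step 1
Reactants: 1 ethyl (3S)-3-hydroxybutanoate
Product: 2 ethyl (2S,3S)-3-hydroxy-2-methylbutanoate
Conditions: LiN(iPr)2 (2.2 equiv), THF, −78 → −20 °C; MeI, DMPU, −78 → 0 °C; aq. NH4Cl
Reagents that add atoms: iodomethane, CI
Why: Fráter–Seebach alkylation, in which the chelated lithium alkoxide–enolate dianion is methylated on the face away from the C3 methyl group, which sets C2 anti to the hydroxyl and should give the (2S,3S) isomer.

Step 2
Reactants: 2 ethyl (2S,3S)-3-hydroxy-2-methylbutanoate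
Product: 3 ethyl (2S,3S)-3-(TBS-oxy)-2-methylbutanoate
Conditions: TBSCl, imidazole, DMF, rt
Reagents that add atoms: tert-butyldimethylsilyl chloride, CC(C)(C)[Si](C)(C)Cl
Why: Standard silylation of a secondary alcohol with a silyl chloride and imidazole, which touches no stereocentre.

Step 3
Reactants: 3 ethyl (2S,3S)-3-(TBS-oxy)-2-methylbutanoate
Product: 4 (2S,3S)-3-(TBS-oxy)-2-methylbutanal
Conditions: iBu2AlH (1.05 equiv), CH2Cl2, −78 °C; aq. potassium sodium tartrate; used crude
Reagents that add atoms: none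
Why: Partial ester reduction with iBu2AlH stops at the aldehyde because the aluminium hemiacetal survives at −78 °C until work-up, and the cold, non-basic conditions should leave the α-stereocentre intact.

Step 4
Reactants: 4 (2S,3S)-3-(TBS-oxy)-2-methylbutanal; 5 2-(triphenylphosphoranylidene)propanal
Product: 6 (2E,4R,5S)-5-(TBS-oxy)-2,4-dimethylhex-2-enal
Conditions: PhMe, 90 °C
Reagents that add atoms: none
Why: Wittig olefination with a stabilised formyl ylide, whose reversible addition step should give the (E)-trisubstituted enal directly at the aldehyde oxidation level.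

Step 5
Reactants: 6 (2E,4R,5S)-5-(TBS-oxy)-2,4-dimethylhex-2-enal; 7 ethyl 2-(triphenylphosphoranylidene)propanoate
Product: 8 ethyl (2E,4E,6R,7S)-7-(TBS-oxy)-2,4,6-trimethylocta-2,4-dienoate
Conditions: PhMe, 80 °C
Reagents that add atoms: none
Why: Second Wittig olefination with a stabilised ester ylide, which should again give the (E)-alkene and complete the (2E,4E)-dienoate.

Step 6
Reactants: 8 ethyl (2E,4E,6R,7S)-7-(TBS-oxy)-2,4,6-trimethylocta-2,4-dienoate
Product: 9 (2E,4E,6R,7S)-7-(TBS-oxy)-2,4,6-trimethylocta-2,4-dien-1-ol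
Conditions: iBu2AlH (2.5 equiv), CH2Cl2, −78 °C; aq. potassium sodium tartrate
Reagents that add atoms: none
Why: 1,2-Reduction of a conjugated ester to the allylic alcohol with iBu2AlH, which leaves the silyl ether and both alkenes untouched.

Step 7
Reactants: 9 (2E,4E,6R,7S)-7-(TBS-oxy)-2,4,6-trimethylocta-2,4-dien-1-ol
Product: 10 [(2S,3S)-3-[(2E,4R,5S)-5-(TBS-oxy)-4-methylhex-2-en-2-yl]-2-methyloxiran-2-yl]methanol
Conditions: Ti(OiPr)4 (10 mol %), L-(+)-diethyl tartrate (12 mol %), t-BuOOH (2 equiv), 4 Å molecular sieves, CH2Cl2, −20 °C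
Reagents that add atoms: tert-butyl hydroperoxide, CC(C)(C)OO
Why: Sharpless asymmetric epoxidation, in which only the allylic C2=C3 alkene is held on titanium through the alkoxide and L-(+)-diethyl tartrate should deliver oxygen to the face that gives the (2S,3S)-epoxide, setting both epoxide stereocentres under reagent control.

Step 8
Reactants: 10 [(2S,3S)-3-[(2E,4R,5S)-5-(TBS-oxy)-4-methylhex-2-en-2-yl]-2-methyloxiran-2-yl]methanol
Product: 12 (2R,3S)-3-[(2E,4R,5S)-5-(TBS-oxy)-4-methylhex-2-en-2-yl]-2-methyloxirane-2-carboxylic acid, via epoxy aldehyde 11 (not isolated)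
Conditions: TEMPO (20 mol %), PhI(OAc)2 (2.5 equiv), MeCN/aq. pH 7 phosphate buffer, 0 °C → rt
Reagents that add atoms: water, O
Why: Oxoammonium (TEMPO) oxidation of the primary alcohol through the aldehyde and its hydrate to the acid, under buffered conditions that should spare the vinyl epoxide, the alkene and the silyl ether.

Step 9
Reactants: 12 (2R,3S)-3-[(2E,4R,5S)-5-(TBS-oxy)-4-methylhex-2-en-2-yl]-2-methyloxirane-2-carboxylic acid; 13 (E)-4-methoxybut-3-en-2-one
Product: 15 (4E)-1-[(2R,3S)-3-[(2E,4R,5S)-5-(TBS-oxy)-4-methylhex-2-en-2-yl]-2-methyloxiran-2-yl]-5-methoxypent-4-ene-1,3-dione, via acyl imidazole 14 (not isolated)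
Conditions: 1,1'-carbonyldiimidazole (1.05 equiv), THF, rt; then added to 13 (3.2 equiv)/LiN(SiMe3)2 (3.2 equiv), THF, −78 → −40 °C; aq. NH4Cl
Reagents that add atoms: none
Why: Crossed Claisen condensation in which the acyl imidazole, having no α-hydrogen, acylates the kinetic lithium enolate of 13 at its methyl carbon, the excess enolate deprotonating imidazole and the 1,3-diketone as it forms.

Step 10
Reactants: 15 (4E)-1-[(2R,3S)-3-[(2E,4R,5S)-5-(TBS-oxy)-4-methylhex-2-en-2-yl]-2-methyloxiran-2-yl]-5-methoxypent-4-ene-1,3-dione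
Product: 16 2-[(2R,3S)-3-[(2E,4R,5S)-5-(TBS-oxy)-4-methylhex-2-en-2-yl]-2-methyloxiran-2-yl]-4H-pyran-4-one
Conditions: pyridinium p-toluenesulfonate (0.2 equiv), PhMe, 50 °C
Reagents that add atoms: none
Why: Acid-catalysed 6-endo oxa-conjugate addition of the diketone enol to the β-methoxy enone with loss of methanol, a known 4-pyranone synthesis run here with a mild pyridinium acid to spare the vinyl epoxide.

Step 11
Reactants: 16 2-[(2R,3S)-3-[(2E,4R,5S)-5-(TBS-oxy)-4-methylhex-2-en-2-yl]-2-methyloxiran-2-yl]-4H-pyran-4-one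
Product: 18 2-[(2R,3S)-3-[(2E,4R,5S)-5-(TBS-oxy)-4-methylhex-2-en-2-yl]-2-methyloxiran-2-yl]-4-methylidene-4H-pyran, via silyl carbinol 17 (not isolated)
Conditions: Me3SiCH2Li (1.3 equiv), THF, −78 °C; KOtBu (1.5 equiv), −78 → 0 °C; cold aq. NaHCO3/pentane work-up; used at once
Reagents that add atoms: (trimethylsilyl)methyllithium, [Li]C[Si](C)(C)C
Why: Peterson olefination, in which the organolithium adds 1,2 to the pyranone carbonyl and the potassium β-silyl alkoxide loses silanolate by syn-elimination, so the exocyclic methylene forms under basic conditions without passing through a pyrylium salt.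

Step 12
Reactants: 19 (R)-lactic acid
Product: 20 (2R,5R)-2-tert-butyl-5-methyl-1,3-dioxolan-4-one
Conditions: t-BuCHO, p-toluenesulfonic acid (cat.), pentane, reflux with water separator; recrystallisation at −78 °C
Reagents that add atoms: pivalaldehyde, CC(C)(C)C=O
Why: Acid-catalysed acetalisation of the α-hydroxy acid with pivalaldehyde, whose favoured cis isomer (tert-butyl and methyl on the same face) is purified by crystallisation so that the acetal carbon stores the chirality of lactic acid.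

Step 13
Reactants: 20 (2R,5R)-2-tert-butyl-5-methyl-1,3-dioxolan-4-one
Product: 21 (2R,5S)-5-[(benzyloxy)methyl]-2-tert-butyl-5-methyl-1,3-dioxolan-4-one
Conditions: LiN(iPr)2 (1.1 equiv), THF, −78 °C; BnOCH2Cl (1.3 equiv), −78 → −30 °C
Reagents that add atoms: benzyl chloromethyl ether, ClCOCc1ccccc1
Why: Enolate alkylation with self-regeneration of the stereocentre, in which the planar lithium enolate is attacked by the reactive chloromethyl ether on the face opposite the tert-butyl group, so that CH2OBn replaces H with retention and C5 becomes the (S) quaternary centre.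

Step 14
Reactants: 21 (2R,5S)-5-[(benzyloxy)methyl]-2-tert-butyl-5-methyl-1,3-dioxolan-4-one
Product: 22 (2S)-3-(benzyloxy)-2-hydroxy-2-methylpropanoic acid
Conditions: LiOH, THF/H2O, 0 °C → rt; 1 M HCl to pH 2
Reagents that add atoms: lithium hydroxide, [Li+].[OH-]
Why: Saponification of the lactone-acetal, in which hydroxide opens the dioxolanone and the released hemiacetal collapses with loss of pivalaldehyde, leaving the quaternary stereocentre untouched.

Step 15
Reactants: 22 (2S)-3-(benzyloxy)-2-hydroxy-2-methylpropanoic acid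
Product: 23 (2S)-2,3-dihydroxy-2-methylpropanoic acid
Conditions: H2 (1 atm), Pd/C, MeOH, rt
Reagents that add atoms: none
Why: Catalytic hydrogenolysis of the benzyl ether, which needs no aqueous work-up and so delivers the water-soluble diol acid by filtration and evaporation.

Step 16
Reactants: 23 (2S)-2,3-dihydroxy-2-methylpropanoic acid
Product: 25 (2S)-2-methyl-2,3-bis(TES-oxy)propanoic acid, via silyl ester 24 (not isolated)
Conditions: Et3SiOTf (3.5 equiv), 2,6-lutidine, CH2Cl2, −78 → 0 °C; then THF/H2O, 0 °C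
Reagents that add atoms: triethylsilyl trifluoromethanesulfonate, CC[Si](CC)(CC)OS(=O)(=O)C(F)(F)F
Why: Persilylation with a silyl triflate and a hindered pyridine base covers the tertiary and primary hydroxyls and the acid, after which water hydrolyses only the labile silyl ester.

Step 17
Reactants: 18 2-[(2R,3S)-3-[(2E,4R,5S)-5-(TBS-oxy)-4-methylhex-2-en-2-yl]-2-methyloxiran-2-yl]-4-methylidene-4H-pyran; 25 (2S)-2-methyl-2,3-bis(TES-oxy)propanoic acid
Product: 27 (3S)-3-methyl-1-[(4E)-2-[(2R,3S)-3-[(2E,4R,5S)-5-(TBS-oxy)-4-methylhex-2-en-2-yl]-2-methyloxiran-2-yl]-4H-pyran-4-ylidene]-3,4-bis(TES-oxy)butan-2-one, via acid chloride 26 (not isolated)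
Conditions: 25 (1.3 equiv), 1-chloro-N,N,2-trimethylprop-1-en-1-amine (1.2 equiv), CH2Cl2, 0 °C → rt; then added to 18, Et3N, DMAP (cat.), CH2Cl2, −40 → 0 °C
Reagents that add atoms: none
Why: C-Acylation of a 4-methylenepyran (the anhydrobase of a 4-methylpyrylium salt), a known reaction of these enamine-like trienes in which the exocyclic carbon attacks the acid chloride, made under neutral conditions with the α-chloroenamine, and triethylamine deprotonates the resulting acylmethylpyrylium ion to the push–pull pyranylidene ketone.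

Step 18
Reactants: 27 (3S)-3-methyl-1-[(4E)-2-[(2R,3S)-3-[(2E,4R,5S)-5-(TBS-oxy)-4-methylhex-2-en-2-yl]-2-methyloxiran-2-yl]-4H-pyran-4-ylidene]-3,4-bis(TES-oxy)butan-2-one
Product: 28 (2S)-2-methyl-3-oxo-4-[(4E)-2-[(2R,3S)-3-[(2E,4R,5S)-5-(TBS-oxy)-4-methylhex-2-en-2-yl]-2-methyloxiran-2-yl]-4H-pyran-4-ylidene]-2-(TES-oxy)butanal
Conditions: (COCl)2, DMSO, CH2Cl2, −78 → −35 °C; Et3N, −78 → 0 °C
Reagents that add atoms: none
Why: Direct Swern oxidation of a primary triethylsilyl ether, in which chlorodimethylsulfonium chloride exchanges only the least hindered silyl ether for an alkoxysulfonium ion that triethylamine converts into the aldehyde, so the tertiary TES and secondary TBS ethers remain and no free primary alcohol, prone to silyl migration from O7 and retro-aldol loss of formaldehyde, is ever formed.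

Step 19
Reactants: 28 (2S)-2-methyl-3-oxo-4-[(4E)-2-[(2R,3S)-3-[(2E,4R,5S)-5-(TBS-oxy)-4-methylhex-2-en-2-yl]-2-methyloxiran-2-yl]-4H-pyran-4-ylidene]-2-(TES-oxy)butanal
Product: 29 (7S,8R)-3-[(2R,3S)-3-[(2E,4R,5S)-5-(TBS-oxy)-4-methylhex-2-en-2-yl]-2-methyloxiran-2-yl]-8-hydroxy-7-methyl-7-(TES-oxy)-7,8-dihydro-6H-isochromen-6-one
Conditions: DABCO (1.0 equiv), t-BuOH (5 equiv), MeCN, 0 °C → rt
Reagents that add atoms: none
Why: Proposed new method: DABCO should add reversibly to C1, the unsubstituted oxygen-bearing end of the dienone O2–C1=C8a–C4a=C5–C6=O, to give a zwitterionic 2-ammonio-2H-pyran dienolate whose γ-carbon C8a attacks the C8 aldehyde, after which proton transfer from C8a (shuttled by t-BuOH) and expulsion of the amine from the N,O-acetal carbon C1 restore the C1=C8a enol ether. The closest known reaction types are the amine-catalysed Morita–Baylis–Hillman reactions of chromones and 4-pyranones at the carbon α to the carbonyl and the intramolecular Morita–Baylis–Hillman cyclisations of enone aldehydes, extended here by one vinylogous unit. Ring A (C8a, C4a, C5, C6, C7, C8) closes in a 6-(enolendo)-exo-trig mode. The new C8 stereocentre is set under control of C7: in the half-chair transition state the aldehyde oxygen should lie antiperiplanar to the non-chelating C7–OSiEt3 bond (Cornforth-type dipole arrangement) and pseudoaxial, away from C1–H (allylic 1,3-strain), which puts O8 trans to O7 and gives (8R). The step needs amine addition at C1 and not at C3 and bond formation through C8a and not C5, which the fully substituted C9 on C3 and the impossibility of a four-membered ring through C5 secure, while the aldehyde cannot enolise and the C4a=C5 geometry is immaterial because that bond is single in the adduct.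

Step 20
Reactants: 29 (7S,8R)-3-[(2R,3S)-3-[(2E,4R,5S)-5-(TBS-oxy)-4-methylhex-2-en-2-yl]-2-methyloxiran-2-yl]-8-hydroxy-7-methyl-7-(TES-oxy)-7,8-dihydro-6H-isochromen-6-one
Product: 30 pestaphilone D
Conditions: Bu4NF, AcOH (1:1), THF, 0 °C → rt
Reagents that add atoms: none
Why: Fluoride-mediated cleavage of both silyl ethers with acetic-acid-buffered Bu4NF, a near-neutral desilylation chosen to spare the vinyl epoxide and the base-sensitive isochromenone core.

Compound list
1 | ethyl (3S)-3-hydroxybutanoate | C[C@H](O)CC(=O)OCC | starting material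
2 | ethyl (2S,3S)-3-hydroxy-2-methylbutanoate | CCOC(=O)[C@@H](C)[C@H](C)O | intermediate
3 | ethyl (2S,3S)-3-[(tert-butyldimethylsilyl)oxy]-2-methylbutanoate | CCOC(=O)[C@@H](C)[C@H](C)O[Si](C)(C)C(C)(C)C | intermediate
4 | (2S,3S)-3-[(tert-butyldimethylsilyl)oxy]-2-methylbutanal | O=C[C@@H](C)[C@H](C)O[Si](C)(C)C(C)(C)C | intermediate
5 | 2-(triphenylphosphoranylidene)propanal | CC(C=O)=P(c1ccccc1)(c1ccccc1)c1ccccc1 | starting material
6 | (2E,4R,5S)-5-[(tert-butyldimethylsilyl)oxy]-2,4-dimethylhex-2-enal | C/C(=C\[C@@H](C)[C@H](C)O[Si](C)(C)C(C)(C)C)C=O | intermediate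
7 | ethyl 2-(triphenylphosphoranylidene)propanoate | CCOC(=O)C(C)=P(c1ccccc1)(c1ccccc1)c1ccccc1 | starting material
8 | ethyl (2E,4E,6R,7S)-7-[(tert-butyldimethylsilyl)oxy]-2,4,6-trimethylocta-2,4-dienoate | C/C(=C\[C@@H](C)[C@H](C)O[Si](C)(C)C(C)(C)C)/C=C(\C)C(=O)OCC | intermediate
9 | (2E,4E,6R,7S)-7-[(tert-butyldimethylsilyl)oxy]-2,4,6-trimethylocta-2,4-dien-1-ol | C/C(=C\[C@@H](C)[C@H](C)O[Si](C)(C)C(C)(C)C)/C=C(\C)CO | intermediate
10 | [(2S,3S)-3-[(2E,4R,5S)-5-[(tert-butyldimethylsilyl)oxy]-4-methylhex-2-en-2-yl]-2-methyloxiran-2-yl]methanol | C/C(=C\[C@@H](C)[C@H](C)O[Si](C)(C)C(C)(C)C)[C@@H]1O[C@@]1(C)CO | intermediate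
11 | (2R,3S)-3-[(2E,4R,5S)-5-[(tert-butyldimethylsilyl)oxy]-4-methylhex-2-en-2-yl]-2-methyloxirane-2-carbaldehyde; not isolated | C/C(=C\[C@@H](C)[C@H](C)O[Si](C)(C)C(C)(C)C)[C@@H]1O[C@@]1(C)C=O | intermediate
12 | (2R,3S)-3-[(2E,4R,5S)-5-[(tert-butyldimethylsilyl)oxy]-4-methylhex-2-en-2-yl]-2-methyloxirane-2-carboxylic acid | C/C(=C\[C@@H](C)[C@H](C)O[Si](C)(C)C(C)(C)C)[C@@H]1O[C@@]1(C)C(=O)O | intermediate
13 | (E)-4-methoxybut-3-en-2-one | CO/C=C/C(C)=O | starting material
14 | [(2R,3S)-3-[(2E,4R,5S)-5-[(tert-butyldimethylsilyl)oxy]-4-methylhex-2-en-2-yl]-2-methyloxiran-2-yl](1H-imidazol-1-yl)methanone; not isolated | C/C(=C\[C@@H](C)[C@H](C)O[Si](C)(C)C(C)(C)C)[C@@H]1O[C@@]1(C)C(=O)n2ccnc2 | intermediate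
15 | (4E)-1-[(2R,3S)-3-[(2E,4R,5S)-5-[(tert-butyldimethylsilyl)oxy]-4-methylhex-2-en-2-yl]-2-methyloxiran-2-yl]-5-methoxypent-4-ene-1,3-dione | C/C(=C\[C@@H](C)[C@H](C)O[Si](C)(C)C(C)(C)C)[C@@H]1O[C@@]1(C)C(=O)CC(=O)/C=C/OC | intermediate
16 | 2-[(2R,3S)-3-[(2E,4R,5S)-5-[(tert-butyldimethylsilyl)oxy]-4-methylhex-2-en-2-yl]-2-methyloxiran-2-yl]-4H-pyran-4-one | C/C(=C\[C@@H](C)[C@H](C)O[Si](C)(C)C(C)(C)C)[C@@H]1O[C@@]1(C)C1=CC(=O)C=CO1 | intermediate
17 | 2-[(2R,3S)-3-[(2E,4R,5S)-5-[(tert-butyldimethylsilyl)oxy]-4-methylhex-2-en-2-yl]-2-methyloxiran-2-yl]-4-[(trimethylsilyl)methyl]-4H-pyran-4-ol (both epimers at the carbinol carbon, as its alkoxide); not isolated | C/C(=C\[C@@H](C)[C@H](C)O[Si](C)(C)C(C)(C)C)[C@@H]1O[C@@]1(C)C1=CC(O)(C[Si](C)(C)C)C=CO1 | intermediate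
18 | 2-[(2R,3S)-3-[(2E,4R,5S)-5-[(tert-butyldimethylsilyl)oxy]-4-methylhex-2-en-2-yl]-2-methyloxiran-2-yl]-4-methylidene-4H-pyran | C/C(=C\[C@@H](C)[C@H](C)O[Si](C)(C)C(C)(C)C)[C@@H]1O[C@@]1(C)C1=CC(=C)C=CO1 | intermediate
19 | (R)-lactic acid, (2R)-2-hydroxypropanoic acid | C[C@@H](O)C(=O)O | starting material
20 | (2R,5R)-2-tert-butyl-5-methyl-1,3-dioxolan-4-one | C[C@H]1O[C@@H](C(C)(C)C)OC1=O | intermediate
21 | (2R,5S)-5-[(benzyloxy)methyl]-2-tert-butyl-5-methyl-1,3-dioxolan-4-one | C[C@@]1(COCc2ccccc2)O[C@@H](C(C)(C)C)OC1=O | intermediate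
22 | (2S)-3-(benzyloxy)-2-hydroxy-2-methylpropanoic acid | OC(=O)[C@@](C)(O)COCc1ccccc1 | intermediate
23 | (2S)-2,3-dihydroxy-2-methylpropanoic acid | OC(=O)[C@@](C)(O)CO | intermediate
24 | triethylsilyl (2S)-2-methyl-2,3-bis[(triethylsilyl)oxy]propanoate; not isolated | CC[Si](CC)(CC)OC(=O)[C@@](C)(O[Si](CC)(CC)CC)CO[Si](CC)(CC)CC | intermediate
25 | (2S)-2-methyl-2,3-bis[(triethylsilyl)oxy]propanoic acid | OC(=O)[C@@](C)(O[Si](CC)(CC)CC)CO[Si](CC)(CC)CC | intermediate
26 | (2S)-2-methyl-2,3-bis[(triethylsilyl)oxy]propanoyl chloride; not isolated | ClC(=O)[C@@](C)(O[Si](CC)(CC)CC)CO[Si](CC)(CC)CC | intermediate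
27 | (3S)-3-methyl-1-[(4E)-2-[(2R,3S)-3-[(2E,4R,5S)-5-[(tert-butyldimethylsilyl)oxy]-4-methylhex-2-en-2-yl]-2-methyloxiran-2-yl]-4H-pyran-4-ylidene]-3,4-bis[(triethylsilyl)oxy]butan-2-one | C/C(=C\[C@@H](C)[C@H](C)O[Si](C)(C)C(C)(C)C)[C@@H]1O[C@@]1(C)C1=C/C(=C/C(=O)[C@@](C)(O[Si](CC)(CC)CC)CO[Si](CC)(CC)CC)C=CO1 | intermediate
28 | (2S)-2-methyl-3-oxo-4-[(4E)-2-[(2R,3S)-3-[(2E,4R,5S)-5-[(tert-butyldimethylsilyl)oxy]-4-methylhex-2-en-2-yl]-2-methyloxiran-2-yl]-4H-pyran-4-ylidene]-2-[(triethylsilyl)oxy]butanal | C/C(=C\[C@@H](C)[C@H](C)O[Si](C)(C)C(C)(C)C)[C@@H]1O[C@@]1(C)C1=C/C(=C/C(=O)[C@@](C)(O[Si](CC)(CC)CC)C=O)C=CO1 | intermediate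
29 | (7S,8R)-3-[(2R,3S)-3-[(2E,4R,5S)-5-[(tert-butyldimethylsilyl)oxy]-4-methylhex-2-en-2-yl]-2-methyloxiran-2-yl]-8-hydroxy-7-methyl-7-[(triethylsilyl)oxy]-7,8-dihydro-6H-isochromen-6-one | C/C(=C\[C@@H](C)[C@H](C)O[Si](C)(C)C(C)(C)C)[C@@H]1O[C@@]1(C)C1=CC2=CC(=O)[C@@](C)(O[Si](CC)(CC)CC)[C@H](O)C2=CO1 | intermediate
30 | pestaphilone D, (7S,8R)-7,8-dihydroxy-3-[(2R,3S)-3-[(2E,4R,5S)-5-hydroxy-4-methylhex-2-en-2-yl]-2-methyloxiran-2-yl]-7-methyl-7,8-dihydro-6H-isochromen-6-one | C/C(=C\[C@@H](C)[C@H](C)O)[C@@H]1O[C@@]1(C)C1=CC2=CC(=O)[C@@](C)(O)[C@H](O)C2=CO1 | target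

Total steps: 20. Longest linear sequence: 15 steps (steps 1–11 and 17–20); the lactic acid branch (steps 12–16) joins at step 17.

Steps most likely to fail

1. Step 19 (proposed new method). The amine may not add at C1 to a useful extent, turnover may stall at the proton-transfer stage, the formyl ketone may be lost by retro-Claisen cleavage, or facial selectivity at C8 may be poor. The fallback, built on known chemistry, closes the same C8–C8a bond by a Nozaki–Hiyama–Kishi reaction of a C8a iodide. It sets out from pyranone 16. Amine-mediated α-iodination (I2, pyridine, CH2Cl2), in which the amine adds at the unsubstituted pyranone C6 (future C1) and the adjacent α-carbon (future C8a) is iodinated, should give the 5-iodopyranone F1. Peterson methylenation as in step 11 leads through the iodo silyl carbinol F2 to the iodo methylenepyran F3. Acylation with 26 as in step 17 gives the iodo pyranylidene ketone F4, and direct Swern oxidation as in step 18 gives the iodo aldehyde F5, whose push–pull double bond should rotate to the reactive geometry. CrCl2 with catalytic NiCl2 (DMF/THF, rt) then turns the alkenyl iodide into an alkenylchromium species that adds to the aldehyde only, closing ring A and returning to the route at 29.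

2. Step 17. The electron-rich methylenepyran 18 may oligomerise or oxidise before the hindered, α-quaternary acid chloride reacts, or acylation may be too slow to compete. The fallback attaches the C5–C6 unit as an alkyne and unveils the ketone by rearrangement, so 18 is not needed. It sets out from acid 25 (as its chloride 26) and pyranone 16. LiAlH(OtBu)3 (THF, −78 °C) reduces 26 to the silyloxy aldehyde F6. Ohira–Bestmann homologation (dimethyl (1-diazo-2-oxopropyl)phosphonate, K2CO3, MeOH) gives the terminal alkyne F7. Its lithium acetylide (n-BuLi, THF, −78 °C) adds to the carbonyl of 16 to give the propargylic carbinol F8. Meyer–Schuster rearrangement (catalytic Ph3PAuNTf2 in wet THF, or pyridinium p-toluenesulfonate) moves the oxygen from C4a to C6 and returns to the route at 27.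

3. Step 18. The activated sulfoxide may attack the electron-rich pyranylidene system or the vinyl epoxide before the hindered neopentyl-type silyl ether is exchanged, or the tertiary silyl ether may be lost. The fallback separates unmasking from oxidation and uses a non-electrophilic oxidant. It sets out from 27. Buffered HF·pyridine (pyridine, THF, 0 °C) should remove only the primary TES group to give the primary alcohol F9, and Dess–Martin oxidation (NaHCO3, CH2Cl2, 0 °C) then returns to the route at 28.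

Further compounds
F1 | step 19 | 2-[(2R,3S)-3-[(2E,4R,5S)-5-[(tert-butyldimethylsilyl)oxy]-4-methylhex-2-en-2-yl]-2-methyloxiran-2-yl]-5-iodo-4H-pyran-4-one | C/C(=C\[C@@H](C)[C@H](C)O[Si](C)(C)C(C)(C)C)[C@@H]1O[C@@]1(C)C1=CC(=O)C(I)=CO1
F2 | step 19 | 2-[(2R,3S)-3-[(2E,4R,5S)-5-[(tert-butyldimethylsilyl)oxy]-4-methylhex-2-en-2-yl]-2-methyloxiran-2-yl]-5-iodo-4-[(trimethylsilyl)methyl]-4H-pyran-4-ol (both carbinol epimers) | C/C(=C\[C@@H](C)[C@H](C)O[Si](C)(C)C(C)(C)C)[C@@H]1O[C@@]1(C)C1=CC(O)(C[Si](C)(C)C)C(I)=CO1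
F3 | step 19 | 2-[(2R,3S)-3-[(2E,4R,5S)-5-[(tert-butyldimethylsilyl)oxy]-4-methylhex-2-en-2-yl]-2-methyloxiran-2-yl]-5-iodo-4-methylidene-4H-pyran | C/C(=C\[C@@H](C)[C@H](C)O[Si](C)(C)C(C)(C)C)[C@@H]1O[C@@]1(C)C1=CC(=C)C(I)=CO1
F4 | step 19 | (3S)-1-[(4Z)-5-iodo-2-[(2R,3S)-3-[(2E,4R,5S)-5-[(tert-butyldimethylsilyl)oxy]-4-methylhex-2-en-2-yl]-2-methyloxiran-2-yl]-4H-pyran-4-ylidene]-3-methyl-3,4-bis[(triethylsilyl)oxy]butan-2-one | C/C(=C\[C@@H](C)[C@H](C)O[Si](C)(C)C(C)(C)C)[C@@H]1O[C@@]1(C)C1=C/C(=C/C(=O)[C@@](C)(O[Si](CC)(CC)CC)CO[Si](CC)(CC)CC)C(I)=CO1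
F5 | step 19 | (2S)-4-[(4Z)-5-iodo-2-[(2R,3S)-3-[(2E,4R,5S)-5-[(tert-butyldimethylsilyl)oxy]-4-methylhex-2-en-2-yl]-2-methyloxiran-2-yl]-4H-pyran-4-ylidene]-2-methyl-3-oxo-2-[(triethylsilyl)oxy]butanal | C/C(=C\[C@@H](C)[C@H](C)O[Si](C)(C)C(C)(C)C)[C@@H]1O[C@@]1(C)C1=C/C(=C/C(=O)[C@@](C)(O[Si](CC)(CC)CC)C=O)C(I)=CO1
F6 | step 17 | (2S)-2-methyl-2,3-bis[(triethylsilyl)oxy]propanal | O=C[C@@](C)(O[Si](CC)(CC)CC)CO[Si](CC)(CC)CC
F7 | step 17 | (3R)-3-methyl-3,4-bis[(triethylsilyl)oxy]but-1-yne | C#C[C@@](C)(O[Si](CC)(CC)CC)CO[Si](CC)(CC)CC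
F8 | step 17 | 2-[(2R,3S)-3-[(2E,4R,5S)-5-[(tert-butyldimethylsilyl)oxy]-4-methylhex-2-en-2-yl]-2-methyloxiran-2-yl]-4-[(3R)-3-methyl-3,4-bis[(triethylsilyl)oxy]but-1-yn-1-yl]-4H-pyran-4-ol (both carbinol epimers) | C/C(=C\[C@@H](C)[C@H](C)O[Si](C)(C)C(C)(C)C)[C@@H]1O[C@@]1(C)C1=CC(O)(C#C[C@@](C)(O[Si](CC)(CC)CC)CO[Si](CC)(CC)CC)C=CO1
F9 | step 18 | (3S)-4-hydroxy-3-methyl-1-[(4E)-2-[(2R,3S)-3-[(2E,4R,5S)-5-[(tert-butyldimethylsilyl)oxy]-4-methylhex-2-en-2-yl]-2-methyloxiran-2-yl]-4H-pyran-4-ylidene]-3-[(triethylsilyl)oxy]butan-2-one | C/C(=C\[C@@H](C)[C@H](C)O[Si](C)(C)C(C)(C)C)[C@@H]1O[C@@]1(C)C1=C/C(=C/C(=O)[C@@](C)(O[Si](CC)(CC)CC)CO)C=CO1
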